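**Strategy.** The target is cut at the C5–C6 bond (C1 allyl bridgehead, C2=C3(OMe), C4 acetoxy carbon, C5 methoxy bridgehead, C6 aryl, C7 methyl, C8 bridging ketone). The oxygenated C5 lies in the cyclopentanone ring (C1, C7, C6, C5, C8) between the C4 and C8 carbonyl carbons, the signature of an alpha-ketol shift. In one operation the shift moves C6 from carbinol carbon C4 to dione carbon C5, contracts a six-membered ring to that cyclopentanone, sets the C5 stereocentre and forms the conjugated enone. The precursor is a bridgehead-hydroxy bicyclo[2.2.2]octene-2,3-dione, the desilylated endo Diels–Alder adduct of a 3-silyloxy ortho-quinone and (E)-isoelemicin.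

Key step: step 8

Remarks on the chemistry (assumptions):
- The labels C1–C8 are kept for the same atoms in every intermediate; in the bicyclo[2.2.2] compounds label C4 is locant 4, C5 locant 3, C8 locant 2, C3 locant 5, C2 locant 6, C6 locant 8 and C7 locant 7.
- The bridgehead oxygen must be a free hydroxyl for the shift, so it is carried as a silyl ether from commercial 4-allyl-2,6-dimethoxyphenol onward and never as a methyl ether.
- The cycloaddition is run thermally without a chelating Lewis acid and the racemic adduct is resolved on a chiral phase; it is assumed that the (1S,4S,7S,8R) fraction is identified by X-ray or ECD analysis.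
- All bicyclo[2.2.2]octene-2,3-diones are handled in the dark, because such diones can lose CO photochemically.

Step 1
Reactants: 1 4-allyl-2,6-dimethoxyphenol
Product: 2 tert-butyl[2,6-dimethoxy-4-(prop-2-en-1-yl)phenoxy]dimethylsilane
Conditions: TBSCl, imidazole, DMF, rt
Reagents that add atoms: tert-butyldimethylsilyl chloride, CC(C)(C)[Si](C)(C)Cl
Why: Imidazole-promoted silylation of a phenol, which marks the one oxygen that must later become the free bridgehead hydroxyl and blocks the wrong quinone tautomer.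

Step 2
Reactants: 2 tert-butyl[2,6-dimethoxy-4-(prop-2-en-1-yl)phenoxy]dimethylsilane
Product: 3 [3-bromo-2,6-dimethoxy-4-(prop-2-en-1-yl)phenoxy](tert-butyl)dimethylsilane
Conditions: NBS (1.0 equiv), MeCN, 0 °C → rt
Reagents that add atoms: N-bromosuccinimide, O=C1CCC(=O)N1Br
Why: Electrophilic aromatic bromination with NBS in a polar solvent; the two free ring positions are equivalent by symmetry and activated ortho/para by the methoxy groups, and the terminal alkene is much less nucleophilic than the ring.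

Step 3
Reactants: 3 [3-bromo-2,6-dimethoxy-4-(prop-2-en-1-yl)phenoxy](tert-butyl)dimethylsilane
Product: 6 3-[(tert-butyldimethylsilyl)oxy]-2,4-dimethoxy-6-(prop-2-en-1-yl)phenol, via aryllithium 4 (not isolated), via dimethyl arylboronate 5 (not isolated)
Conditions: n-BuLi (1.05 equiv), THF, −78 °C; B(OMe)3, −78 °C → rt; 30% H2O2, aq NaHCO3, 0 °C
Reagents that add atoms: hydrogen peroxide, OO (phenol oxygen of 6); n-butyllithium, [Li]CCCC (lithium of 4 only); trimethyl borate, COB(OC)OC (boron and methoxy groups of 5 only)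
Why: Bromine–lithium exchange at −78 °C outruns allylic deprotonation, immediate borylation traps the aryllithium and oxidative ipso-hydroxylation of the boronate gives the phenol; the silyl ether is meta to the carbanion, so no silyl migration is expected.

Step 4
Reactants: 7 5-bromo-1,2,3-trimethoxybenzene; 8 (E)-prop-1-en-1-ylboronic acid
Product: 9 (E)-isoelemicin, 1,2,3-trimethoxy-5-[(1E)-prop-1-en-1-yl]benzene
Conditions: Pd(PPh3)4 (3 mol %), K2CO3, 1,4-dioxane/H2O, 90 °C
Reagents that add atoms: none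
Why: Suzuki–Miyaura coupling transfers the propenyl group with retention of the E geometry, which later fixes the trans relation of aryl and methyl.

Step 5
Reactants: 6 3-[(tert-butyldimethylsilyl)oxy]-2,4-dimethoxy-6-(prop-2-en-1-yl)phenol; 9 (E)-isoelemicin
Product: 11 racemic (1RS,4RS,7RS,8SR)-4-[(tert-butyldimethylsilyl)oxy]-5-methoxy-7-methyl-1-(prop-2-en-1-yl)-8-(3,4,5-trimethoxyphenyl)bicyclo[2.2.2]oct-5-ene-2,3-dione (aryl endo; methyl exo), via ortho-quinone 10 (not isolated)
Conditions: IBX (1.2 equiv), 9 (3 equiv), DMF, rt → 45 °C, dark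
Reagents that add atoms: 2-iodoxybenzoic acid (IBX), O=C1OI(=O)(O)c2ccccc21
Why: IBX delivers oxygen to the methoxy-bearing ortho carbon and methanol is lost (oxidative demethylation of a guaiacol to an ortho-quinone), and the quinone is trapped in a thermal Diels–Alder reaction as a carbodiene, the nucleophilic methyl-bearing alkene carbon bonding to the allyl-bearing terminus and the benzylic carbon to the silyloxy-bearing terminus; suprafacial addition keeps aryl and methyl trans and the endo transition state places the aryl syn to the new C=C bridge, so all four stereocentres are set relative to one another as a racemate.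

Step 6
Reactants: 11 racemic (1RS,4RS,7RS,8SR)-4-[(tert-butyldimethylsilyl)oxy]-5-methoxy-7-methyl-1-(prop-2-en-1-yl)-8-(3,4,5-trimethoxyphenyl)bicyclo[2.2.2]oct-5-ene-2,3-dione
Product: 12 (1S,4S,7S,8R)-4-[(tert-butyldimethylsilyl)oxy]-5-methoxy-7-methyl-1-(prop-2-en-1-yl)-8-(3,4,5-trimethoxyphenyl)bicyclo[2.2.2]oct-5-ene-2,3-dione
Conditions: preparative SFC, amylose tris(3,5-dimethylphenylcarbamate) phase, CO2/i-PrOH, 35 °C, amber glassware
Reagents that add atoms: none
Why: Chromatographic resolution on a chiral stationary phase separates the two enantiomers of 11 without any bond change, and because the four stereocentres arose together this one separation fixes the absolute configuration of every centre carried to the target, the (1R,4R,7R,8S) enantiomer being removed.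

Step 7
Reactants: 12 (1S,4S,7S,8R)-4-[(tert-butyldimethylsilyl)oxy]-5-methoxy-7-methyl-1-(prop-2-en-1-yl)-8-(3,4,5-trimethoxyphenyl)bicyclo[2.2.2]oct-5-ene-2,3-dione
Product: 13 (1S,4S,7S,8R)-4-hydroxy-5-methoxy-7-methyl-1-(prop-2-en-1-yl)-8-(3,4,5-trimethoxyphenyl)bicyclo[2.2.2]oct-5-ene-2,3-dione
Conditions: Bu4NF/AcOH (1:1), THF, 0 °C → rt, dark
Reagents that add atoms: none
Why: Fluoride-mediated desilylation of a tied-back bridgehead silyl ether whose alkoxide is a good leaving group next to the dione; the acetic acid buffer protonates the alkoxide at once and spares the enol ether, so the shift is reserved for the next step and no stereocentre is touched.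

Step 8
Reactants: 13 (1S,4S,7S,8R)-4-hydroxy-5-methoxy-7-methyl-1-(prop-2-en-1-yl)-8-(3,4,5-trimethoxyphenyl)bicyclo[2.2.2]oct-5-ene-2,3-dione
Product: 14 (1S,5R,6R,7S)-5-hydroxy-3-methoxy-7-methyl-1-(prop-2-en-1-yl)-6-(3,4,5-trimethoxyphenyl)bicyclo[3.2.1]oct-2-ene-4,8-dione
Conditions: KN(SiMe3)2 (1.05 equiv), THF, −78 → −40 °C; AcOH, −78 °C
Reagents that add atoms: none
Why: KN(SiMe3)2 converts the C4 hydroxyl into its potassium alkoxide, and as that oxygen becomes the C4 carbonyl the C4–C6 sigma bond migrates across one face to the neighbouring C5 carbonyl carbon, C6 keeping its configuration, after which the new C5 alkoxide is protonated by the cold acetic acid quench. The closest known reaction type is the alpha-ketol (acyloin) rearrangement that interconverts bridgehead ketols of bicyclo[2.2.2]octanones and bicyclo[3.2.1]octanones. The cyclopentanone ring C1–C7–C6–C5–C8 is closed by contraction of the six-membered ring C1–C7–C6–C4–C5–C8 through the three-centre transition state of the 1,2-shift, so no separate cyclisation event is involved. The new stereocentre C5 is dictated by the cage, since C6 can only reach the face of the C5 carbonyl that is turned towards the C6–C7 bridge, which gives 5R. The selectivity needed is migration of C6 in preference to the vinylic C3, and it is secured under reversible alkoxide conditions because only the C6 shift exchanges the dipole-opposed 1,2-dione for a conjugated 2-methoxy enone and an alkoxide flanked by two carbonyls. A second shift of the C4 acyl carbon from C5 to C8 is suppressed by low temperature, a single equivalent of a non-nucleophilic base and the cold quench, and Al(OiPr)3 is avoided because it could reduce the dione by hydride transfer.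

Step 9
Reactants: 14 (1S,5R,6R,7S)-5-hydroxy-3-methoxy-7-methyl-1-(prop-2-en-1-yl)-6-(3,4,5-trimethoxyphenyl)bicyclo[3.2.1]oct-2-ene-4,8-dione
Product: 15 (1S,5R,6R,7S)-3,5-dimethoxy-7-methyl-1-(prop-2-en-1-yl)-6-(3,4,5-trimethoxyphenyl)bicyclo[3.2.1]oct-2-ene-4,8-dione
Conditions: MeOTf, 2,6-di-tert-butyl-4-methylpyridine, CH2Cl2, 0 °C → rt
Reagents that add atoms: methyl trifluoromethanesulfonate, COS(=O)(=O)C(F)(F)F
Why: O-Methylation of a hindered, electron-poor tertiary alcohol with methyl triflate and a non-nucleophilic pyridine base; no alkoxide is formed, so the ketol cannot shift further or revert, and C5 keeps its configuration.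

Step 10
Reactants: 15 (1S,5R,6R,7S)-3,5-dimethoxy-7-methyl-1-(prop-2-en-1-yl)-6-(3,4,5-trimethoxyphenyl)bicyclo[3.2.1]oct-2-ene-4,8-dione
Product: 16 (1S,4R,5S,6R,7S)-4-hydroxy-3,5-dimethoxy-7-methyl-1-(prop-2-en-1-yl)-6-(3,4,5-trimethoxyphenyl)bicyclo[3.2.1]oct-2-en-8-one
Conditions: NaBH4 (1 equiv), CeCl3·7H2O, MeOH/CH2Cl2, −78 °C; neutral work-up
Reagents that add atoms: none
Why: Luche 1,2-reduction; CeCl3 activates the conjugated C4 carbonyl, which can be chelated by the C3 and C5 methoxy oxygens, while C8 lies between two quaternary carbons, and hydride enters C4 from the face turned to the C8 bridge because the other face is covered by the endo aryl on C6, giving the 4R alcohol with the hydroxyl syn to the C6–C7 bridge.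

Step 11
Reactants: 16 (1S,4R,5S,6R,7S)-4-hydroxy-3,5-dimethoxy-7-methyl-1-(prop-2-en-1-yl)-6-(3,4,5-trimethoxyphenyl)bicyclo[3.2.1]oct-2-en-8-one
Product: 17 (1S,4R,5S,6R,7S)-3,5-dimethoxy-7-methyl-8-oxo-1-(prop-2-en-1-yl)-6-(3,4,5-trimethoxyphenyl)bicyclo[3.2.1]oct-2-en-4-yl acetate
Conditions: Ac2O, pyridine, DMAP (cat.), CH2Cl2, 0 °C → rt
Reagents that add atoms: acetic anhydride, CC(=O)OC(C)=O
Why: DMAP-catalysed acylation of the secondary allylic alcohol under mild amine conditions that should not trigger retro-aldol opening of the beta-hydroxy ketone; the C–O bond at C4 is not broken, so the configuration is retained.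

**Compound list**

1 | 4-allyl-2,6-dimethoxyphenol | C=CCc1cc(OC)c(O)c(OC)c1 | starting material
2 | tert-butyl[2,6-dimethoxy-4-(prop-2-en-1-yl)phenoxy]dimethylsilane | C=CCc1cc(OC)c(O[Si](C)(C)C(C)(C)C)c(OC)c1 | intermediate
3 | [3-bromo-2,6-dimethoxy-4-(prop-2-en-1-yl)phenoxy](tert-butyl)dimethylsilane | C=CCc1cc(OC)c(O[Si](C)(C)C(C)(C)C)c(OC)c1Br | intermediate
4 | {3-[(tert-butyldimethylsilyl)oxy]-2,4-dimethoxy-6-(prop-2-en-1-yl)phenyl}lithium | C=CCc1cc(OC)c(O[Si](C)(C)C(C)(C)C)c(OC)c1[Li] | intermediate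
5 | dimethyl {3-[(tert-butyldimethylsilyl)oxy]-2,4-dimethoxy-6-(prop-2-en-1-yl)phenyl}boronate | C=CCc1cc(OC)c(O[Si](C)(C)C(C)(C)C)c(OC)c1B(OC)OC | intermediate
6 | 3-[(tert-butyldimethylsilyl)oxy]-2,4-dimethoxy-6-(prop-2-en-1-yl)phenol | C=CCc1cc(OC)c(O[Si](C)(C)C(C)(C)C)c(OC)c1O | intermediate
7 | 5-bromo-1,2,3-trimethoxybenzene | COc1cc(Br)cc(OC)c1OC | starting material
8 | (E)-prop-1-en-1-ylboronic acid | C/C=C/B(O)O | starting material
9 | (E)-isoelemicin, 1,2,3-trimethoxy-5-[(1E)-prop-1-en-1-yl]benzene | C/C=C/c1cc(OC)c(OC)c(OC)c1 | intermediate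
10 | 3-[(tert-butyldimethylsilyl)oxy]-4-methoxy-6-(prop-2-en-1-yl)cyclohexa-3,5-diene-1,2-dione | C=CCC1=CC(OC)=C(O[Si](C)(C)C(C)(C)C)C(=O)C1=O | intermediate
11 | racemic (1RS,4RS,7RS,8SR)-4-[(tert-butyldimethylsilyl)oxy]-5-methoxy-7-methyl-1-(prop-2-en-1-yl)-8-(3,4,5-trimethoxyphenyl)bicyclo[2.2.2]oct-5-ene-2,3-dione (both enantiomers) | C=CC[C@]12C=C(OC)[C@](O[Si](C)(C)C(C)(C)C)(C(=O)C1=O)[C@@H](c1cc(OC)c(OC)c(OC)c1)[C@@H]2C.C=CC[C@@]12C=C(OC)[C@@](O[Si](C)(C)C(C)(C)C)(C(=O)C1=O)[C@H](c1cc(OC)c(OC)c(OC)c1)[C@H]2C | intermediate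
12 | (1S,4S,7S,8R)-4-[(tert-butyldimethylsilyl)oxy]-5-methoxy-7-methyl-1-(prop-2-en-1-yl)-8-(3,4,5-trimethoxyphenyl)bicyclo[2.2.2]oct-5-ene-2,3-dione | C=CC[C@]12C=C(OC)[C@](O[Si](C)(C)C(C)(C)C)(C(=O)C1=O)[C@@H](c1cc(OC)c(OC)c(OC)c1)[C@@H]2C | intermediate
13 | (1S,4S,7S,8R)-4-hydroxy-5-methoxy-7-methyl-1-(prop-2-en-1-yl)-8-(3,4,5-trimethoxyphenyl)bicyclo[2.2.2]oct-5-ene-2,3-dione | C=CC[C@]12C=C(OC)[C@](O)(C(=O)C1=O)[C@@H](c1cc(OC)c(OC)c(OC)c1)[C@@H]2C | intermediate
14 | (1S,5R,6R,7S)-5-hydroxy-3-methoxy-7-methyl-1-(prop-2-en-1-yl)-6-(3,4,5-trimethoxyphenyl)bicyclo[3.2.1]oct-2-ene-4,8-dione | C=CC[C@]12C=C(OC)C(=O)[C@](O)(C1=O)[C@@H](c1cc(OC)c(OC)c(OC)c1)[C@@H]2C | intermediate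
15 | (1S,5R,6R,7S)-3,5-dimethoxy-7-methyl-1-(prop-2-en-1-yl)-6-(3,4,5-trimethoxyphenyl)bicyclo[3.2.1]oct-2-ene-4,8-dione | C=CC[C@]12C=C(OC)C(=O)[C@](OC)(C1=O)[C@@H](c1cc(OC)c(OC)c(OC)c1)[C@@H]2C | intermediate
16 | (1S,4R,5S,6R,7S)-4-hydroxy-3,5-dimethoxy-7-methyl-1-(prop-2-en-1-yl)-6-(3,4,5-trimethoxyphenyl)bicyclo[3.2.1]oct-2-en-8-one | C=CC[C@]12C=C(OC)[C@@H](O)[C@](OC)(C1=O)[C@@H](c1cc(OC)c(OC)c(OC)c1)[C@@H]2C | intermediate
17 | (1S,4R,5S,6R,7S)-3,5-dimethoxy-7-methyl-8-oxo-1-(prop-2-en-1-yl)-6-(3,4,5-trimethoxyphenyl)bicyclo[3.2.1]oct-2-en-4-yl acetate | C=CC[C@]12C=C(OC)[C@@H](OC(C)=O)[C@](OC)(C1=O)[C@@H](c1cc(OC)c(OC)c(OC)c1)[C@@H]2C | target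

**Step count.** Total: 11 steps. Longest linear sequence: 10 steps (1 → 2 → 3 → 6 → 11 → 12 → 13 → 14 → 15 → 16 → 17); step 4 is a one-step side branch.

**Steps most likely to fail**

Step 8. The danger is that the new C5 alkoxide undergoes a second 1,2-shift (the C4 acyl carbon moving from C5 to C8, giving a bicyclo[3.3.0] isomer), or that the vinylic C3 migrates under kinetic conditions. The fallback sets out from 12 and comes back at 14, and never generates a free alkoxide. The silyl ether 12 is treated with MeAl(OC6H2-4-Br-2,6-tBu2)2 in CH2Cl2 at −78 → 0 °C. The shift then runs as a Lewis-acid-promoted rearrangement of an alpha-silyloxy ketone with transfer of the silyl group to the new C5 oxygen, giving (1S,5R,6R,7S)-5-[(tert-butyldimethylsilyl)oxy]-3-methoxy-7-methyl-1-(prop-2-en-1-yl)-6-(3,4,5-trimethoxyphenyl)bicyclo[3.2.1]oct-2-ene-4,8-dione F1. Buffered Bu4NF/AcOH in THF then frees 14.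

Step 5. The transient quinone may be lost to dimerisation or to cleavage of its vinylogous silyl ether before it is trapped, or the alkene may add with the opposite orientation or across the two carbonyl oxygens. The fallback sets out from 9 and comes back at 15; it replaces steps 5 to 9 with a cationic [5+2] cycloaddition and is held in reserve because it also gives up the ketol shift. Commercial 2,3,4-trimethoxyphenol is O-allylated (allyl bromide, K2CO3, acetone) to 1,2,3-trimethoxy-4-(prop-2-en-1-yloxy)benzene F2. Aromatic Claisen rearrangement (N,N-diethylaniline, 190 °C) moves the allyl group to the only free ortho position, giving 6-allyl-2,3,4-trimethoxyphenol F3. PhI(OAc)2 in MeOH gives the para-quinone monoketal 2-allyl-4,4,5,6-tetramethoxycyclohexa-2,5-dien-1-one F4. Me3SiOTf (1.1 equiv) in MeCN at −40 °C ionises the ketal, and the resulting cation adds 9 across the two carbons flanking the ring carbonyl (the future C1 and C5), the methyl-bearing alkene carbon bonding to the allyl-bearing carbon and the aryl ending endo. Loss of the methyl group from the oxocarbenium at C4 gives racemic (1RS,5SR,6SR,7RS)-3,5-dimethoxy-7-methyl-1-(prop-2-en-1-yl)-6-(3,4,5-trimethoxyphenyl)bicyclo[3.2.1]oct-2-ene-4,8-dione F5. Resolution on the chiral phase of step 6 gives 15 and removes its enantiomer.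

Step 10. Hydride may be delivered to the strained C8 ketone in competition with, or ahead of, the conjugated C4 carbonyl. The fallback sets out from 15 and comes back at 17, replacing steps 10 and 11. Excess NaBH4 with CeCl3·7H2O in MeOH at 0 °C reduces both carbonyls to (1S,4R,5R,6R,7S,8S)-3,5-dimethoxy-7-methyl-1-(prop-2-en-1-yl)-6-(3,4,5-trimethoxyphenyl)bicyclo[3.2.1]oct-2-ene-4,8-diol F6 (4R as in 16; the C8 configuration is drawn as 8S and is immaterial because that centre is removed again). Ac2O in pyridine without DMAP acetylates only the C4 hydroxyl, since the C8 carbinol lies between two quaternary carbons, giving (1S,4R,5R,6R,7S,8S)-8-hydroxy-3,5-dimethoxy-7-methyl-1-(prop-2-en-1-yl)-6-(3,4,5-trimethoxyphenyl)bicyclo[3.2.1]oct-2-en-4-yl acetate F7. Dess–Martin periodinane in CH2Cl2 re-oxidises C8 to give 17.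

**Further compounds**

F1 | step 8 | (1S,5R,6R,7S)-5-[(tert-butyldimethylsilyl)oxy]-3-methoxy-7-methyl-1-(prop-2-en-1-yl)-6-(3,4,5-trimethoxyphenyl)bicyclo[3.2.1]oct-2-ene-4,8-dione | C=CC[C@]12C=C(OC)C(=O)[C@](O[Si](C)(C)C(C)(C)C)(C1=O)[C@@H](c1cc(OC)c(OC)c(OC)c1)[C@@H]2C
F2 | step 5 | 1,2,3-trimethoxy-4-(prop-2-en-1-yloxy)benzene | C=CCOc1ccc(OC)c(OC)c1OC
F3 | step 5 | 6-allyl-2,3,4-trimethoxyphenol | C=CCc1cc(OC)c(OC)c(OC)c1O
F4 | step 5 | 2-allyl-4,4,5,6-tetramethoxycyclohexa-2,5-dien-1-one | C=CCC1=CC(OC)(OC)C(OC)=C(OC)C1=O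
F5 | step 5 | racemic (1RS,5SR,6SR,7RS)-3,5-dimethoxy-7-methyl-1-(prop-2-en-1-yl)-6-(3,4,5-trimethoxyphenyl)bicyclo[3.2.1]oct-2-ene-4,8-dione (both enantiomers) | C=CC[C@]12C=C(OC)C(=O)[C@](OC)(C1=O)[C@@H](c1cc(OC)c(OC)c(OC)c1)[C@@H]2C.C=CC[C@@]12C=C(OC)C(=O)[C@@](OC)(C1=O)[C@H](c1cc(OC)c(OC)c(OC)c1)[C@H]2C
F6 | step 10 | (1S,4R,5R,6R,7S,8S)-3,5-dimethoxy-7-methyl-1-(prop-2-en-1-yl)-6-(3,4,5-trimethoxyphenyl)bicyclo[3.2.1]oct-2-ene-4,8-diol | C=CC[C@]12C=C(OC)[C@@H](O)[C@](OC)([C@H]1O)[C@@H](c1cc(OC)c(OC)c(OC)c1)[C@@H]2C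
F7 | step 10 | (1S,4R,5R,6R,7S,8S)-8-hydroxy-3,5-dimethoxy-7-methyl-1-(prop-2-en-1-yl)-6-(3,4,5-trimethoxyphenyl)bicyclo[3.2.1]oct-2-en-4-yl acetate | C=CC[C@]12C=C(OC)[C@@H](OC(C)=O)[C@](OC)([C@H]1O)[C@@H](c1cc(OC)c(OC)c(OC)c1)[C@@H]2C
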